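**Plan**

- Numbering runs from the lactone carbonyl C1 to the methyl C22, with C9 the cyclopropane CH2. The retrosynthesis cuts C11–C12 (alkenylzinc plus C11 aldehyde), the lactone O–C1 bond, the two bonds from C9 to C8 and C10 (methylene transfer to E-C8=C10), C8=C10 (Wittig) and C7–O (enamine oxygenation), and finally rejoins C1 and C8 as a ring alkene.
- Enabling feature: C1–C8 are the eight ring carbons of (1Z,5Z)-cycloocta-1,5-diene. Opening one ring alkene makes C1 an ester and C8 an aldehyde, the other ring alkene persists as Z-C4=C5 of the later eight-membered lactone (O, C1–C7), and C7 is the unbranched CH2 next to the C8 aldehyde, where an enamine can be oxygenated.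
- Forward order: ozonolysis; C7–O; C8=C10 with the C11 alcohol; cyclopropane C8–C9–C10 (first ring); lactone (second ring); C11 aldehyde; union at C11–C12 with the C12–C22 alkyne made from (Z)-dec-4-enal; desilylation.
- Stereochemistry: C7 from L-proline; C8 and C10 from the (S,S)-dioxaborolane ligand, backed by the C7 carbinol; C14 from D-proline; C11 from the amino alcohol (+)-MIB. Both Z-alkenes are bought in; E-C12=C13 comes from syn-hydroboration.

Key step: step 2

Remark: the target SMILES is read as 4Z,7R,8R,10R,11R,12E,14S,16Z; the enantiomers of the dioxaborolane ligand and of MIB are chosen by analogy with the established facial sense of these reagent families.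

**Step 1**
Reactants: 1 (1Z,5Z)-cycloocta-1,5-diene
Product: 3 methyl (Z)-8-oxooct-4-enoate, via methoxy hydroperoxide 2 (not isolated)
Conditions: O3 (ca. 0.5 equiv), NaHCO3, CH2Cl2/MeOH, −78 °C; then Ac2O, Et3N, CH2Cl2, 0 °C to rt
Reagents that add atoms: ozone, [O-][O+]=O; methanol, CO
Why: Unsymmetrical ozonolysis: with the diene in excess only one of the two equivalent ring alkenes should be cleaved, methanol traps the carbonyl oxide as the methoxy hydroperoxide while the other terminus appears as the aldehyde, and acetylation followed by base-induced loss of acetic acid turns the hydroperoxide terminus into the methyl ester, leaving the second cis ring alkene as Z-C4=C5.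

**Step 2**
Reactants: 3 methyl (Z)-8-oxooct-4-enoate; 4 nitrosobenzene
Product: 5 methyl (4Z,7R)-7-(anilinooxy)-8-oxooct-4-enoate
Conditions: 3 (1.2 equiv), 4 (1.0 equiv), L-proline [(S)-pyrrolidine-2-carboxylic acid] (20 mol%), DMSO, rt, 30 min; cold Et2O/brine work-up, used crude at once
Reagents that add atoms: none
Why: L-Proline and the C8 aldehyde of 3 form an iminium ion that tautomerises to the (E)-enamine over C7=C8, and in a cyclic hydrogen-bonded transition state the carboxylic acid hands its proton to the nitroso nitrogen while C7 bonds to the nitroso oxygen, after which water hydrolyses the α-oxy iminium ion to 5 and returns the catalyst. This is a direct case of the known proline-catalysed α-aminoxylation of linear aldehydes with nitrosobenzene, the nitroso aldol reaction in its O-selective mode. No ring is formed, only the C7–O bond. C7 is the one new stereocentre and is controlled by the catalyst alone: the acid group on the pyrrolidine brings the electrophile onto the enamine face on its own side, which with L-proline corresponds to (7R), as the target requires. The step must be O-selective (proton transfer to nitrogen in the transition state), face-selective (catalyst) and must stop after one oxygenation; the substrate helps in that C7 is a plain CH2 between the aldehyde and C6, the C1 ester neither condenses with the amine nor enolises, and Z-C4=C5 is insulated from the carbonyl by C6 and cannot slip into conjugation, while the fragile product is taken on without purification.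

**Step 3**
Reactants: 5 methyl (4Z,7R)-7-(anilinooxy)-8-oxooct-4-enoate; 6 (triphenylphosphoranylidene)acetaldehyde
Product: 8 methyl (4Z,7R,8E)-7-(anilinooxy)-10-hydroxydeca-4,8-dienoate, via enal 7 (not isolated)
Conditions: 6 (1.3 equiv), CH2Cl2, 0 °C to rt; then MeOH, CeCl3·7H2O, NaBH4, −20 °C
Reagents that add atoms: none
Why: Wittig olefination with the stabilised formyl ylide should give the (E)-enal from the activated α-oxy aldehyde without added base, and Luche reduction then reduces only the enal carbonyl in the 1,2-sense, sparing the methyl ester, the N–O bond and both alkenes.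

**Step 4**
Reactants: 8 methyl (4Z,7R,8E)-7-(anilinooxy)-10-hydroxydeca-4,8-dienoate
Product: 9 methyl (4Z,7R,8E)-7,10-dihydroxydeca-4,8-dienoate
Conditions: Zn dust, AcOH, EtOH, rt
Reagents that add atoms: none
Why: Dissolving-metal reduction cleaves the weak N–O bond of the O-alkyl N-arylhydroxylamine to aniline and the free C7 alcohol, the C7–O bond is untouched so the configuration is retained, and the ester and alkenes are inert.

**Step 5**
Reactants: 9 methyl (4Z,7R,8E)-7,10-dihydroxydeca-4,8-dienoate
Product: 10 methyl (4Z,7R)-7-hydroxy-7-[(1R,2R)-2-(hydroxymethyl)cyclopropyl]hept-4-enoate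
Conditions: (4S,5S)-2-butyl-N,N,N',N'-tetramethyl-1,3,2-dioxaborolane-4,5-dicarboxamide (1.3 equiv), Zn(CH2I)2·DME (from Et2Zn, CH2I2, DME; 4 equiv), CH2Cl2, −10 °C to rt; aq. NH4Cl
Reagents that add atoms: diiodomethane, ICI
Why: Charette asymmetric cyclopropanation (Simmons–Smith type): the zinc alkoxide of the C11 allylic alcohol binds to boron of the ligand, an amide carbonyl holds the zinc carbenoid and methylene is delivered stereospecifically to one face of E-C8=C10 (trans-cyclopropane), the (S,S)-ligand being the enantiomer expected to give (8R,10R), while the C7 zinc alkoxide directs to the same face through the conformer in which C7–H eclipses the alkene (matched case) and the Z-C4=C5 alkene, not allylic to oxygen, should react much more slowly.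

**Step 6**
Reactants: 10 methyl (4Z,7R)-7-hydroxy-7-[(1R,2R)-2-(hydroxymethyl)cyclopropyl]hept-4-enoate
Product: 11 methyl (4Z,7R)-7-[(1R,2R)-2-({[tert-butyl(dimethyl)silyl]oxy}methyl)cyclopropyl]-7-hydroxyhept-4-enoate
Conditions: TBSCl (1.05 equiv), imidazole, CH2Cl2, −20 to 0 °C
Reagents that add atoms: tert-butyl(chloro)dimethylsilane (TBSCl), CC(C)(C)[Si](C)(C)Cl
Why: Silyl ether formation, in which the unhindered primary cyclopropylmethanol should react with the bulky silyl chloride far faster than the secondary C7 carbinol, so that one equivalent at low temperature gives the mono-ether.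

**Step 7**
Reactants: 11 methyl (4Z,7R)-7-[(1R,2R)-2-({[tert-butyl(dimethyl)silyl]oxy}methyl)cyclopropyl]-7-hydroxyhept-4-enoate
Product: 12 (4Z,7R)-7-[(1R,2R)-2-({[tert-butyl(dimethyl)silyl]oxy}methyl)cyclopropyl]-7-hydroxyhept-4-enoic acid
Conditions: LiOH·H2O, THF/MeOH/H2O, 0 °C to rt; then 0.5 M HCl to pH 4, 0 °C
Reagents that add atoms: lithium hydroxide, [Li+].[OH-]
Why: Saponification of the unhindered methyl ester under conditions that leave the silyl ether, the cyclopropane and the Z-alkene unchanged, with mild acidification to keep the silyl group.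

**Step 8**
Reactants: 12 (4Z,7R)-7-[(1R,2R)-2-({[tert-butyl(dimethyl)silyl]oxy}methyl)cyclopropyl]-7-hydroxyhept-4-enoic acid
Product: 14 (5Z,8R)-8-[(1R,2R)-2-({[tert-butyl(dimethyl)silyl]oxy}methyl)cyclopropyl]-3,4,7,8-tetrahydro-2H-oxocin-2-one, via mixed anhydride 13 (not isolated)
Conditions: 2,4,6-trichlorobenzoyl chloride, Et3N, THF, rt; then slow addition to 4-(dimethylamino)pyridine, toluene, 80 °C (final ca. 2 mM)
Reagents that add atoms: none
Why: Yamaguchi lactonisation, in which the acylpyridinium formed from the mixed anhydride is captured by the C7 hydroxyl under high dilution, the Z-C4=C5 alkene folding the chain so that the eight-membered ring closes with less transannular strain than a saturated one, and acylation at oxygen leaves C7 untouched.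

**Step 9**
Reactants: 14 (5Z,8R)-8-[(1R,2R)-2-({[tert-butyl(dimethyl)silyl]oxy}methyl)cyclopropyl]-3,4,7,8-tetrahydro-2H-oxocin-2-one
Product: 15 (5Z,8R)-8-[(1R,2R)-2-(hydroxymethyl)cyclopropyl]-3,4,7,8-tetrahydro-2H-oxocin-2-one
Conditions: HF·pyridine, pyridine, THF, 0 °C to rt
Reagents that add atoms: none
Why: Fluoride-driven desilylation under pyridine buffering, which should leave the lactone and the cyclopropane unchanged.

**Step 10**
Reactants: 15 (5Z,8R)-8-[(1R,2R)-2-(hydroxymethyl)cyclopropyl]-3,4,7,8-tetrahydro-2H-oxocin-2-one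
Product: 16 (1R,2R)-2-[(2R,4Z)-8-oxo-3,6,7,8-tetrahydro-2H-oxocin-2-yl]cyclopropane-1-carbaldehyde
Conditions: Dess–Martin periodinane, NaHCO3, CH2Cl2, 0 °C to rt
Reagents that add atoms: none
Why: Dess–Martin oxidation of the primary alcohol to the aldehyde under buffered, non-enolising conditions, so that the trans-cyclopropane carbon C10 next to the new carbonyl should not epimerise and the lactone stays intact.

**Step 11**
Reactants: 17 (Z)-dec-4-enal; 4 nitrosobenzene
Product: 19 (2S,4Z)-2-(anilinooxy)dec-4-en-1-ol, via aminoxy aldehyde 18 (not isolated)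
Conditions: 17 (1.2 equiv), 4 (1.0 equiv), D-proline [(R)-pyrrolidine-2-carboxylic acid] (20 mol%), DMSO, rt; then EtOH, NaBH4, 0 °C
Reagents that add atoms: none
Why: Proline-catalysed α-aminoxylation as in step 2 but with the mirror-image catalyst, whose acid group steers the nitroso oxygen to the opposite enamine face and so sets (S) at the carbon that becomes C14, the labile aldehyde being fixed at once as the alcohol by borohydride reduction.

**Step 12**
Reactants: 19 (2S,4Z)-2-(anilinooxy)dec-4-en-1-ol
Product: 20 (2S,4Z)-dec-4-ene-1,2-diol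
Conditions: Zn dust, AcOH, EtOH, rt
Reagents that add atoms: none
Why: Dissolving-metal N–O reduction as in step 4, which leaves the C–O bond, the stereocentre and the Z-alkene untouched.

**Step 13**
Reactants: 20 (2S,4Z)-dec-4-ene-1,2-diol
Product: 21 (2S,4Z)-1,2-bis(triethylsilyloxy)dec-4-ene
Conditions: TESCl (2.5 equiv), imidazole, 4-(dimethylamino)pyridine (cat.), CH2Cl2, 0 °C to rt
Reagents that add atoms: chlorotriethylsilane (TESCl), CC[Si](Cl)(CC)CC
Why: Exhaustive silylation of both hydroxyl groups with an unhindered silyl chloride under nucleophilic catalysis.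

**Step 14**
Reactants: 21 (2S,4Z)-1,2-bis(triethylsilyloxy)dec-4-ene
Product: 22 (2S,4Z)-2-(triethylsilyloxy)dec-4-enal
Conditions: (COCl)2, DMSO, CH2Cl2, −78 to −40 °C; then Et3N, −78 to 0 °C
Reagents that add atoms: none
Why: Swern oxidation applied to the bis-silyl ether, in which the activated sulfonium species should exchange only the less hindered primary triethylsilyl ether and oxidise that carbon to the aldehyde while the secondary silyl ether stays, the low temperature and brief base contact guarding the α-stereocentre.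

**Step 15**
Reactants: 22 (2S,4Z)-2-(triethylsilyloxy)dec-4-enal
Product: 23 triethyl{[(3S,5Z)-undec-5-en-1-yn-3-yl]oxy}silane
Conditions: dimethyl (1-diazo-2-oxopropyl)phosphonate, K2CO3, MeOH, 0 °C to rt
Reagents that add atoms: dimethyl (1-diazo-2-oxopropyl)phosphonate, CC(=O)C(=[N+]=[N-])P(=O)(OC)OC
Why: Seyferth–Gilbert homologation with the Ohira–Bestmann reagent converts the aldehyde into the terminal alkyne under carbonate conditions mild enough that the α-silyloxy centre and the skipped Z-alkene should survive.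

**Step 16**
Reactants: 23 triethyl{[(3S,5Z)-undec-5-en-1-yn-3-yl]oxy}silane; 16 (1R,2R)-2-[(2R,4Z)-8-oxo-3,6,7,8-tetrahydro-2H-oxocin-2-yl]cyclopropane-1-carbaldehyde
Product: 26 (5Z,8R)-8-{(1R,2R)-2-[(1R,2E,4S,6Z)-1-hydroxy-4-(triethylsilyloxy)dodeca-2,6-dien-1-yl]cyclopropyl}-3,4,7,8-tetrahydro-2H-oxocin-2-one, via alkenylborane 24 (not isolated), via alkenylzinc 25 (not isolated)
Conditions: 23 (1.3 equiv), Cy2BH, toluene, 0 °C to rt; Me2Zn, −78 °C; (2R)-3-exo-morpholinoisoborneol [(+)-MIB, 10 mol%], then 16, −20 to 0 °C; aq. NH4Cl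
Reagents that add atoms: none
Why: Catalytic asymmetric alkenylzinc addition: syn-hydroboration of the terminal alkyne gives the (E)-alkenylborane (the internal Z-alkene reacts much more slowly), boron-to-zinc exchange gives the alkenyl(methyl)zinc, and the zinc aminoalkoxide of (+)-MIB should deliver the alkenyl group to the Re face of the C11 aldehyde (the (−)-ligands of this family add to the Si face), which corresponds to (11R), while the lactone and the silyl ether are inert to organozinc reagents.

**Step 17**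
Reactants: 26 (5Z,8R)-8-{(1R,2R)-2-[(1R,2E,4S,6Z)-1-hydroxy-4-(triethylsilyloxy)dodeca-2,6-dien-1-yl]cyclopropyl}-3,4,7,8-tetrahydro-2H-oxocin-2-one
Product: 27 target
Conditions: HF·pyridine, pyridine, THF, 0 °C
Reagents that add atoms: none
Why: Fluoride-mediated cleavage of the secondary triethylsilyl ether under pyridine buffering, chosen to avoid acid (ionisation of the allylic cyclopropylcarbinol at C11) and strong base (opening of the lactone).

**Compound list**

1 | (1Z,5Z)-cycloocta-1,5-diene | C1C/C=C\CC/C=C\1 | starting material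
2 | (Z)-8-hydroperoxy-8-methoxyoct-4-enal | O=CCC/C=C\CCC(OC)OO | intermediate
3 | methyl (Z)-8-oxooct-4-enoate | O=CCC/C=C\CCC(=O)OC | intermediate
4 | nitrosobenzene | O=Nc1ccccc1 | starting material
5 | methyl (4Z,7R)-7-(anilinooxy)-8-oxooct-4-enoate | O=C[C@H](ONc1ccccc1)C/C=C\CCC(=O)OC | intermediate
6 | (triphenylphosphoranylidene)acetaldehyde | O=CC=P(c1ccccc1)(c1ccccc1)c1ccccc1 | starting material
7 | methyl (4Z,7R,8E)-7-(anilinooxy)-10-oxodeca-4,8-dienoate | O=C/C=C/[C@H](ONc1ccccc1)C/C=C\CCC(=O)OC | intermediate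
8 | methyl (4Z,7R,8E)-7-(anilinooxy)-10-hydroxydeca-4,8-dienoate | OC/C=C/[C@H](ONc1ccccc1)C/C=C\CCC(=O)OC | intermediate
9 | methyl (4Z,7R,8E)-7,10-dihydroxydeca-4,8-dienoate | OC/C=C/[C@H](O)C/C=C\CCC(=O)OC | intermediate
10 | methyl (4Z,7R)-7-hydroxy-7-[(1R,2R)-2-(hydroxymethyl)cyclopropyl]hept-4-enoate | OC[C@@H]1C[C@H]1[C@H](O)C/C=C\CCC(=O)OC | intermediate
11 | methyl (4Z,7R)-7-[(1R,2R)-2-({[tert-butyl(dimethyl)silyl]oxy}methyl)cyclopropyl]-7-hydroxyhept-4-enoate | CC(C)(C)[Si](C)(C)OC[C@@H]1C[C@H]1[C@H](O)C/C=C\CCC(=O)OC | intermediate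
12 | (4Z,7R)-7-[(1R,2R)-2-({[tert-butyl(dimethyl)silyl]oxy}methyl)cyclopropyl]-7-hydroxyhept-4-enoic acid | CC(C)(C)[Si](C)(C)OC[C@@H]1C[C@H]1[C@H](O)C/C=C\CCC(=O)O | intermediate
13 | mixed anhydride of 12 with 2,4,6-trichlorobenzoic acid | CC(C)(C)[Si](C)(C)OC[C@@H]1C[C@H]1[C@H](O)C/C=C\CCC(=O)OC(=O)c1c(Cl)cc(Cl)cc1Cl | intermediate
14 | (5Z,8R)-8-[(1R,2R)-2-({[tert-butyl(dimethyl)silyl]oxy}methyl)cyclopropyl]-3,4,7,8-tetrahydro-2H-oxocin-2-one | CC(C)(C)[Si](C)(C)OC[C@@H]1C[C@H]1[C@H]1C/C=C\CCC(=O)O1 | intermediate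
15 | (5Z,8R)-8-[(1R,2R)-2-(hydroxymethyl)cyclopropyl]-3,4,7,8-tetrahydro-2H-oxocin-2-one | OC[C@@H]1C[C@H]1[C@H]1C/C=C\CCC(=O)O1 | intermediate
16 | (1R,2R)-2-[(2R,4Z)-8-oxo-3,6,7,8-tetrahydro-2H-oxocin-2-yl]cyclopropane-1-carbaldehyde | O=C[C@@H]1C[C@H]1[C@H]1C/C=C\CCC(=O)O1 | intermediate
17 | (Z)-dec-4-enal | CCCCC/C=C\CCC=O | starting material
18 | (2S,4Z)-2-(anilinooxy)dec-4-enal | CCCCC/C=C\C[C@H](ONc1ccccc1)C=O | intermediate
19 | (2S,4Z)-2-(anilinooxy)dec-4-en-1-ol | CCCCC/C=C\C[C@H](ONc1ccccc1)CO | intermediate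
20 | (2S,4Z)-dec-4-ene-1,2-diol | CCCCC/C=C\C[C@H](O)CO | intermediate
21 | (2S,4Z)-1,2-bis(triethylsilyloxy)dec-4-ene | CCCCC/C=C\C[C@H](O[Si](CC)(CC)CC)CO[Si](CC)(CC)CC | intermediate
22 | (2S,4Z)-2-(triethylsilyloxy)dec-4-enal | CCCCC/C=C\C[C@H](O[Si](CC)(CC)CC)C=O | intermediate
23 | triethyl{[(3S,5Z)-undec-5-en-1-yn-3-yl]oxy}silane | CCCCC/C=C\C[C@H](O[Si](CC)(CC)CC)C#C | intermediate
24 | dicyclohexyl[(1E,3S,5Z)-3-(triethylsilyloxy)undeca-1,5-dien-1-yl]borane | CCCCC/C=C\C[C@H](O[Si](CC)(CC)CC)/C=C/B(C1CCCCC1)C1CCCCC1 | intermediate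
25 | methyl[(1E,3S,5Z)-3-(triethylsilyloxy)undeca-1,5-dien-1-yl]zinc | CCCCC/C=C\C[C@H](O[Si](CC)(CC)CC)/C=C/[Zn]C | intermediate
26 | (5Z,8R)-8-{(1R,2R)-2-[(1R,2E,4S,6Z)-1-hydroxy-4-(triethylsilyloxy)dodeca-2,6-dien-1-yl]cyclopropyl}-3,4,7,8-tetrahydro-2H-oxocin-2-one | CCCCC/C=C\C[C@H](O[Si](CC)(CC)CC)/C=C/[C@@H](O)[C@@H]1C[C@H]1[C@H]1C/C=C\CCC(=O)O1 | intermediate
27 | (5Z,8R)-8-{(1R,2R)-2-[(1R,2E,4S,6Z)-1,4-dihydroxydodeca-2,6-dien-1-yl]cyclopropyl}-3,4,7,8-tetrahydro-2H-oxocin-2-one | CCCCC/C=C\C[C@H](O)/C=C/[C@@H](O)[C@@H]1C[C@H]1[C@H]1C/C=C\CCC(=O)O1 | target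

**Step count**

Total: 17 steps. Longest linear sequence: 12 steps (steps 1–10, 16 and 17, from cyclooctadiene). The side chain takes steps 11–15.

**Steps most likely to fail**

Step 16. The catalyst may not fully control the face of the C11 aldehyde, because of uncatalysed background addition or a bias from the adjacent cyclopropane centre. Hydroboration could also stray to the Z-alkene, or methyl transfer could compete. The fallback sets out from 23 and 16 and separates bond formation from stereocontrol. Hydrozirconation of 23 with Cp2Zr(H)Cl followed by iodine should give the vinyl iodide triethyl{[(1E,3S,5Z)-1-iodoundeca-1,5-dien-3-yl]oxy}silane F1. Nozaki–Hiyama–Kishi coupling of F1 with 16 (CrCl2, NiCl2 cat., DMSO) should give, as both C11 epimers, the allylic alcohol (5Z,8R)-8-{(1R,2R)-2-[(2E,4S,6Z)-1-hydroxy-4-(triethylsilyloxy)dodeca-2,6-dien-1-yl]cyclopropyl}-3,4,7,8-tetrahydro-2H-oxocin-2-one F2. Dess–Martin oxidation should merge the epimers into the enone (5Z,8R)-8-{(1R,2R)-2-[(2E,4S,6Z)-4-(triethylsilyloxy)dodeca-2,6-dienoyl]cyclopropyl}-3,4,7,8-tetrahydro-2H-oxocin-2-one F3. Corey–Bakshi–Shibata reduction with 1-methyl-3,3-diphenyl-tetrahydro-1H,3H-pyrrolo[1,2-c][1,3,2]oxazaborole and catecholborane at −78 °C would then set C11, the catalyst being of the handedness that delivers (11R), with the alkenyl arm assumed to act as the larger ketone substituent. The route is rejoined at 26.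

Step 5. With two zinc alkoxides present, the C7 alkoxide may compete for the boron ligand and erode facial control, or methylene may be transferred to the homoallylic Z-C4=C5 alkene. The fallback sets out from 8 and relies on the C7 carbinol as the only directing group. Silylation of the primary alcohol (TBSCl, imidazole) should give methyl (4Z,7R,8E)-7-(anilinooxy)-10-{[tert-butyl(dimethyl)silyl]oxy}deca-4,8-dienoate F4. N–O cleavage with Zn dust in AcOH should give methyl (4Z,7R,8E)-10-{[tert-butyl(dimethyl)silyl]oxy}-7-hydroxydeca-4,8-dienoate F5. Hydroxyl-directed Simmons–Smith cyclopropanation (Et2Zn, CH2I2, CH2Cl2, 0 °C) should then deliver methylene syn to the C7 oxygen through the H-eclipsed conformer, the same (8R,10R) sense. The route is rejoined at 11; steps 4 to 6 are then not needed.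

Step 3. The aminoxy aldehyde may oligomerise or lose the N–O group before the sluggish formyl ylide has reacted, and the enal may be olefinated a second time. The fallback sets out from crude 5 and uses a faster phosphonate olefination. Horner–Wadsworth–Emmons reaction under Masamune–Roush conditions (diethyl {2-[methoxy(methyl)amino]-2-oxoethyl}phosphonate, LiCl, DBU, MeCN, 0 °C) should give the Weinreb amide methyl (4Z,7R,8E)-7-(anilinooxy)-10-[methoxy(methyl)amino]-10-oxodeca-4,8-dienoate F6. Cp2Zr(H)Cl in THF should reduce the amide, but not the methyl ester, to the enal 7. NaBH4/CeCl3 reduction as in step 3 rejoins the route at 8.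

**Further compounds**

F1 | step 16 | triethyl{[(1E,3S,5Z)-1-iodoundeca-1,5-dien-3-yl]oxy}silane | CCCCC/C=C\C[C@H](O[Si](CC)(CC)CC)/C=C/I
F2 | step 16 | (5Z,8R)-8-{(1R,2R)-2-[(2E,4S,6Z)-1-hydroxy-4-(triethylsilyloxy)dodeca-2,6-dien-1-yl]cyclopropyl}-3,4,7,8-tetrahydro-2H-oxocin-2-one, both C11 epimers | CCCCC/C=C\C[C@H](O[Si](CC)(CC)CC)/C=C/C(O)[C@@H]1C[C@H]1[C@H]1C/C=C\CCC(=O)O1
F3 | step 16 | (5Z,8R)-8-{(1R,2R)-2-[(2E,4S,6Z)-4-(triethylsilyloxy)dodeca-2,6-dienoyl]cyclopropyl}-3,4,7,8-tetrahydro-2H-oxocin-2-one | CCCCC/C=C\C[C@H](O[Si](CC)(CC)CC)/C=C/C(=O)[C@@H]1C[C@H]1[C@H]1C/C=C\CCC(=O)O1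
F4 | step 5 | methyl (4Z,7R,8E)-7-(anilinooxy)-10-{[tert-butyl(dimethyl)silyl]oxy}deca-4,8-dienoate | CC(C)(C)[Si](C)(C)OC/C=C/[C@H](ONc1ccccc1)C/C=C\CCC(=O)OC
F5 | step 5 | methyl (4Z,7R,8E)-10-{[tert-butyl(dimethyl)silyl]oxy}-7-hydroxydeca-4,8-dienoate | CC(C)(C)[Si](C)(C)OC/C=C/[C@H](O)C/C=C\CCC(=O)OC
F6 | step 3 | methyl (4Z,7R,8E)-7-(anilinooxy)-10-[methoxy(methyl)amino]-10-oxodeca-4,8-dienoate | CON(C)C(=O)/C=C/[C@H](ONc1ccccc1)C/C=C\CCC(=O)OC
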